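**Plan** (ring numbered C1 = ketone, C2=C3, C4 = methoxy carbon, C6 = quaternary carbon)
- Cuts, in order: aryl–CO bond of the side chain; allyl–C6 bond; ring bonds C1–C6 and C2–C3 together, which releases C1–C2 as an acetaldehyde unit; the C=C of an open-chain enoate; the C4–C5 bond of a homoallylic alcohol.
- Enabling feature: the ring carbonyl C1 and the side-chain carbonyl are 1,4-related through C6, so C1–C6 joins two acceptor carbons and needs polarity reversal (acyl anion C1 adding to an enoate whose β-carbon is C6). The C2=C3 alkene next to the C4 ether is an aldol-type retron, so C3 enters as a dimethyl acetal and C2 as an enol silane carbon.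
- Forward: C3–C6 chain carrying the C4 stereocentre, then the enoate, then one-flask ring closure, then allyl at C6, then the aryl ketone. Helpers: the second acetal methoxy group at C3 (lost by elimination) and a tert-butyl ester standing in for the aryl ketone so the side chain is not enolised during allylation.
- Stereochemistry: C4 from catalytic asymmetric allylboration; the side-chain CH from syn delivery of acyl and H across the (E)-enoate under a chiral triazolylidene; C6 from allylation of the ring enolate anti to the C4 methoxy group.

Key step: step 4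

Remark: 2,2-dimethoxyacetaldehyde is taken as the anhydrous monomer freed from its commercial aqueous solution; the facial sense of both chiral catalysts is assigned by analogy with their reported substrates.

Step 1
Reactants: 1 2,2-dimethoxyacetaldehyde; 2 2-allyl-4,4,5,5-tetramethyl-1,3,2-dioxaborolane
Product: 3 (2R)-1,1-dimethoxypent-4-en-2-ol
Conditions: (R)-TRIP phosphoric acid (5 mol%), 4 Å MS, toluene, −30 °C; aq. NaHCO3
Reagents that add atoms: none
Why: Chiral phosphoric acid-catalysed allylboration through a closed chair transition state should deliver the allyl group to the Re face of the aldehyde and set the carbinol carbon (later C4) as R.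

Step 2
Reactants: 3 (2R)-1,1-dimethoxypent-4-en-2-ol
Product: 4 (4R)-4,5,5-trimethoxypent-1-ene
Conditions: NaH, MeI, THF, 0 °C to rt
Reagents that add atoms: iodomethane CI
Why: Williamson etherification of the alkoxide at oxygen leaves the stereocentre untouched; acetal and alkene are inert to NaH and MeI.

Step 3
Reactants: 4 (4R)-4,5,5-trimethoxypent-1-ene; 5 tert-butyl methacrylate
Product: 6 tert-butyl (2E,5R)-5,6,6-trimethoxy-2-methylhex-2-enoate
Conditions: second-generation Hoveyda–Grubbs catalyst (5 mol%), 5 (6 equiv), CH2Cl2, 40 °C
Reagents that add atoms: none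
Why: Olefin cross-metathesis of the terminal alkene with the methacrylate (in excess, reluctant to homodimerise) should give the trisubstituted enoate as the thermodynamically preferred E isomer; ether and acetal do not interfere.

Step 4
Reactants: 6 tert-butyl (2E,5R)-5,6,6-trimethoxy-2-methylhex-2-enoate; 7 trimethyl(vinyloxy)silane
Product: 10 tert-butyl (2S)-2-[(1S,5R)-5-methoxy-2-oxocyclohex-3-en-1-yl]propanoate, via β-methoxy aldehyde 8 (not isolated), via Stetter adduct 9 (not isolated)
Conditions: 7 (1.5 equiv), TMSOTf (5 mol%), CH2Cl2, −78 °C; Et3N (0.2 equiv), evaporate, toluene; (5aS,10bR)-2-(pentafluorophenyl)-5a,10b-dihydro-4H,6H-indeno[2,1-b][1,2,4]triazolo[4,3-d][1,4]oxazin-2-ium tetrafluoroborate (20 mol%), KHMDS (20 mol%), 23 °C; DBU (1.5 equiv), 23 °C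
Reagents that add atoms: none
Why: TMSOTf ionises the dimethyl acetal of 6 to an oxocarbenium ion that is captured at carbon by enol silane 7 (Mukaiyama aldol-type addition to an acetal), forming the C2–C3 bond of the target ring and aldehyde 8; the triazolylidene then turns the formyl group into a Breslow intermediate (acyl-anion equivalent) that adds to the β-carbon of the enoate (intramolecular Stetter reaction), forming the C1–C6 bond, and DBU removes methanol from β-methoxy ketone 9 by E1cB to give the enone. The closest known reaction types are the acetal–enol silane addition and the enantio- and diastereoselective intramolecular Stetter reaction of aldehydes tethered to α,β-disubstituted enoates with aminoindanol-derived triazolium salts. The single ring closure is 6-exo-trig (acyl carbon onto the enoate β-carbon, C=C exocyclic). The side-chain stereocentre is set as S because the catalyst directs the acyl group to the Si face of the β-carbon and the proton is then passed within the same intermediate to the same face of the ester enolate, a syn addition that the E geometry translates into relative configuration; the ring carbon formed at the same time is erased in step 5, the methoxy carbon created in the first stage is lost in the elimination, and the existing methoxy stereocentre is not touched. The step needs the acetal to react before the enoate, which the much easier ionisation of the acetal secures, and it needs ring closure to outrun loss of methanol from 8, which the poor leaving group, the low carbene and base loading, the reversibility of benzoin-type additions and the irreversible conjugate addition should secure.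

Step 5
Reactants: 10 tert-butyl (2S)-2-[(1S,5R)-5-methoxy-2-oxocyclohex-3-en-1-yl]propanoate; 11 allyl bromide
Product: 12 tert-butyl (2S)-2-[(1R,5R)-5-methoxy-2-oxo-1-(prop-2-en-1-yl)cyclohex-3-en-1-yl]propanoate
Conditions: LiHMDS (1.05 equiv), THF, −78 °C; 11 (3 equiv), −78 to −30 °C
Reagents that add atoms: none
Why: LiHMDS removes the ring proton between ketone and side chain (kinetic cross-conjugated dienolate; the tert-butyl ester is far less acidic and is not enolised), and C-allylation of this enolate should occur anti to the pseudoaxial ring methoxy group, as in α'-alkylations of 4-alkoxycyclohex-2-enones, setting the quaternary carbon as R with allyl trans to methoxy.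

Step 6
Reactants: 12 tert-butyl (2S)-2-[(1R,5R)-5-methoxy-2-oxo-1-(prop-2-en-1-yl)cyclohex-3-en-1-yl]propanoate
Product: 13 (2S)-2-[(1R,5R)-5-methoxy-2-oxo-1-(prop-2-en-1-yl)cyclohex-3-en-1-yl]propanoic acid
Conditions: TFA, CH2Cl2 (1:4), 0 °C to rt
Reagents that add atoms: none
Why: Acidolysis of the tert-butyl ester (E1 loss of 2-methylpropene) frees the acid without base, so neither the α-stereocentre nor the γ-alkoxy enone is enolised.

Step 7
Reactants: 13 (2S)-2-[(1R,5R)-5-methoxy-2-oxo-1-(prop-2-en-1-yl)cyclohex-3-en-1-yl]propanoic acid; 14 (3,4-dimethoxyphenyl)magnesium bromide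
Product: 17 (4R,6R)-6-[(2S)-1-(3,4-dimethoxyphenyl)-1-oxopropan-2-yl]-4-methoxy-6-(prop-2-en-1-yl)cyclohex-2-en-1-one, via acid chloride 15 (not isolated), via arylzinc chloride 16 (not isolated)
Conditions: 1-chloro-N,N,2-trimethylprop-1-en-1-amine, CH2Cl2, 0 °C to rt, evaporate; separately 14, ZnCl2, THF, 0 °C; combine, Pd(PPh3)4 (5 mol%), THF, 0 °C to rt
Reagents that add atoms: 1-chloro-N,N,2-trimethylprop-1-en-1-amine CC(C)=C(Cl)N(C)C (chlorine of 15 only); zinc chloride Cl[Zn]Cl (zinc and chlorine of 16 only)
Why: The acid chloride is formed under neutral conditions and coupled with the arylzinc chloride by zerovalent palladium (Negishi acylation); the organozinc does not add to the enone and no base is present, so the epimerisable centre next to the new aryl ketone should be preserved.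

**Compound list**
1 | 2,2-dimethoxyacetaldehyde | COC(OC)C=O | starting material
2 | 2-allyl-4,4,5,5-tetramethyl-1,3,2-dioxaborolane | C=CCB1OC(C)(C)C(C)(C)O1 | starting material
3 | (2R)-1,1-dimethoxypent-4-en-2-ol | C=CC[C@@H](O)C(OC)OC | intermediate
4 | (4R)-4,5,5-trimethoxypent-1-ene | C=CC[C@@H](OC)C(OC)OC | intermediate
5 | tert-butyl methacrylate | C=C(C)C(=O)OC(C)(C)C | starting material
6 | tert-butyl (2E,5R)-5,6,6-trimethoxy-2-methylhex-2-enoate | CC(C)(C)OC(=O)/C(C)=C/C[C@@H](OC)C(OC)OC | intermediate
7 | trimethyl(vinyloxy)silane | C=CO[Si](C)(C)C | starting material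
8 | tert-butyl (2E,5R)-5,6-dimethoxy-2-methyl-8-oxooct-2-enoate (both epimers at C6) | CC(C)(C)OC(=O)/C(C)=C/C[C@@H](OC)C(OC)CC=O | intermediate
9 | tert-butyl (2S)-2-[(1S,5R)-4,5-dimethoxy-2-oxocyclohexyl]propanoate (both epimers at ring C4) | CC(C)(C)OC(=O)[C@@H](C)[C@@H]1C[C@@H](OC)C(OC)CC1=O | intermediate
10 | tert-butyl (2S)-2-[(1S,5R)-5-methoxy-2-oxocyclohex-3-en-1-yl]propanoate (ring C1 is epimerisable and is planarised in step 5) | CC(C)(C)OC(=O)[C@@H](C)[C@@H]1C[C@@H](OC)C=CC1=O | intermediate
11 | allyl bromide | C=CCBr | starting material
12 | tert-butyl (2S)-2-[(1R,5R)-5-methoxy-2-oxo-1-(prop-2-en-1-yl)cyclohex-3-en-1-yl]propanoate | C=CC[C@]1([C@H](C)C(=O)OC(C)(C)C)C[C@@H](OC)C=CC1=O | intermediate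
13 | (2S)-2-[(1R,5R)-5-methoxy-2-oxo-1-(prop-2-en-1-yl)cyclohex-3-en-1-yl]propanoic acid | C=CC[C@]1([C@H](C)C(=O)O)C[C@@H](OC)C=CC1=O | intermediate
14 | (3,4-dimethoxyphenyl)magnesium bromide | COc1ccc([Mg]Br)cc1OC | starting material
15 | (2S)-2-[(1R,5R)-5-methoxy-2-oxo-1-(prop-2-en-1-yl)cyclohex-3-en-1-yl]propanoyl chloride | C=CC[C@]1([C@H](C)C(=O)Cl)C[C@@H](OC)C=CC1=O | intermediate
16 | chloro(3,4-dimethoxyphenyl)zinc | COc1ccc([Zn]Cl)cc1OC | intermediate
17 | (4R,6R)-6-[(2S)-1-(3,4-dimethoxyphenyl)-1-oxopropan-2-yl]-4-methoxy-6-(prop-2-en-1-yl)cyclohex-2-en-1-one | C=CC[C@]1([C@H](C)C(=O)c2ccc(OC)c(OC)c2)C[C@@H](OC)C=CC1=O | target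

Total step count: 7. Longest linear sequence: 7 steps (1 → 3 → 4 → 6 → 10 → 12 → 13 → 17).

**Steps most likely to fail**

Step 4. Aldehyde 8 may lose methanol under the basic carbene conditions to an (E)-enal that cannot close, or the six-membered Stetter closure may be slow or poorly face-selective.

Step 5. Facial selectivity may be poor because the exocyclic stereocentre can oppose the ring methoxy group, and O-allylation may compete. The fallback sets out from 10 and comes back at 12. LiHMDS followed by allyl chloroformate gives prop-2-en-1-yl (4R)-2-[(2S)-1-tert-butoxy-1-oxopropan-2-yl]-4-methoxycyclohexa-1,5-dien-1-yl carbonate F1. Pd2(dba)3 with (S)-t-Bu-PHOX in toluene (decarboxylative asymmetric allylic alkylation) then forms 12 under catalyst control.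

Step 1. Enantioselectivity may be low because the acetal oxygens compete for the acid catalyst. The fallback sets out from 1 and comes back at 3. It uses stoichiometric reagent control instead: commercial (+)-B-allyldiisopinocampheylborane in Et2O at −78 °C, followed by oxidative work-up (no new compound, F0).

Further compounds
F1 | step 5 | prop-2-en-1-yl (4R)-2-[(2S)-1-tert-butoxy-1-oxopropan-2-yl]-4-methoxycyclohexa-1,5-dien-1-yl carbonate | C=CCOC(=O)OC1=C([C@H](C)C(=O)OC(C)(C)C)C[C@@H](OC)C=C1
F0 | step 1 | none | none
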